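The tetralin ring is cut at both aryl–alkyl bonds, C1–C7 and C2–C7'. This turns ring A into a 1,2-dinucleophile and C7–C8–C8'–C7' into a chiral 1,4-dielectrophile, a γ-aryl-γ-butyrolactone. In one flask lithiated C1 adds to the lactone carbonyl C7, and silane and BF3·OEt2 strip the hemiketal oxygen. The C7'–O bond then ionises, C2 captures the cation, and the last C7–O bond is reduced. The step exploits ring A: C2 and C6 are equivalent, each ortho and para to a methoxy group, while the pendant guaiacyl ring carries the cation. The cis C8/C8' methyl pair comes from desymmetrised meso-2,3-dimethylsuccinic anhydride.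

Key step: step 5

Remark: lignan numbering is used (ring A = C1–C6, chain C7, C8, C8', C7', pendant ring C1'–C6'). Centres written RS are epimer mixtures that converge in step 5. Aryl bromide 3 is taken as a catalogue compound.

Step 1
Reactants: 1 meso-2,3-dimethylsuccinic acid
Product: 2 meso-2,3-dimethylsuccinic anhydride, (3R,4S)-3,4-dimethyloxolane-2,5-dione
Conditions: (CF3CO)2O, CH2Cl2, 0 °C → rt
Reagents that add atoms: none
Why: Cyclodehydration of the 1,4-diacid through its mixed trifluoroacetic anhydride closes the five-membered anhydride under acidic, non-enolising conditions, so the cis (meso) relationship of the two methyl groups should be kept.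

Step 2
Reactants: 3 1-(benzyloxy)-4-bromo-2-methoxybenzene; 2 meso-2,3-dimethylsuccinic anhydride
Product: 6 (2S,3R)-4-[4-(benzyloxy)-3-methoxyphenyl]-2,3-dimethyl-4-oxobutanoic acid, via aryllithium 4 (not isolated), via arylzinc triflate 5 (not isolated)
Conditions: n-BuLi, THF, −78 °C; Zn(OTf)2, −78 °C → rt; 2, [Rh(cod)Cl]2 (catalytic), TADDOL-derived N,N-dimethylphosphoramidite (catalytic, antipode that gives 2S,3R), THF, 50 °C; 1 M HCl
Reagents that add atoms: none
Why: Rhodium-catalysed enantioselective desymmetrisation of a meso succinic anhydride by acyl cross-coupling with an arylzinc reagent, in which the chiral phosphoramidite directs insertion into the acyl C–O bond next to the R-configured carbon only, so that C8' (R) and C8 (S in the acid) are fixed in one stroke without touching either C–H bond.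

Step 3
Reactants: 6 (2S,3R)-4-[4-(benzyloxy)-3-methoxyphenyl]-2,3-dimethyl-4-oxobutanoic acid
Product: 8 (3S,4R,5RS)-5-[4-(benzyloxy)-3-methoxyphenyl]-3,4-dimethyloxolan-2-one, via hydroxy acid 7 (not isolated)
Conditions: NaBH4, MeOH–THF, 0 °C; 1 M HCl, rt
Reagents that add atoms: none
Why: Chemoselective borohydride reduction of the aryl ketone beside the carboxylate followed by acid-induced lactonisation should give the 3,4-cis-dimethyl lactone, and the new carbinol centre C7' need not be controlled because it is ionised in step 5.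

Step 4
Reactants: 9 4-bromo-2,6-dimethoxyphenol
Product: 10 2-(benzyloxy)-5-bromo-1,3-dimethoxybenzene
Conditions: BnBr, K2CO3, DMF, rt
Reagents that add atoms: benzyl bromide BrCc1ccccc1
Why: Williamson ether synthesis on the phenoxide masks the acidic OH before lithiation and places a benzyl group that leaves together with the other one in step 6.

Step 5
Reactants: 10 2-(benzyloxy)-5-bromo-1,3-dimethoxybenzene; 8 (3S,4R,5RS)-5-[4-(benzyloxy)-3-methoxyphenyl]-3,4-dimethyloxolan-2-one
Product: 15 (7'R,8R,8'R)-4,4'-bis(benzyloxy)-3,3',5-trimethoxy-2,7'-cyclolignan, via aryllithium 11 (not isolated), via cyclic hemiketal 12 (not isolated), via diaryltetrahydrofuran 13 (not isolated), via 7-hydroxycyclolignan 14 (not isolated)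
Conditions: 10, n-BuLi, THF–Et2O, −78 °C; 8, −78 °C; AcOH (1 equiv), −78 °C; CH2Cl2, Et3SiH (10 equiv), BF3·OEt2 (5 equiv), −78 °C → rt; aq NaHCO3
Reagents that add atoms: none
Why: Bromine–lithium exchange places the carbanion on C1 of ring A, which adds once to the lactone carbonyl C7 (first bond, C1–C7) to give hemiketal 12; BF3·OEt2 then ionises 12 to the aryl-conjugated oxocarbenium ion, which Et3SiH should reduce at −78 °C to tetrahydrofuran 13 before C8 can enolise. On warming, BF3 opens the oxolane of 13 at the C7'–O bond, the 4-benzyloxy-3-methoxybenzyl cation is attacked by C2 of ring A (second bond, C2–C7') to give 14, and the remaining benzylic C7–O bond is ionised and reduced by the silane to the CH2 group of 15. The closest known reaction types are aryllithium addition to a γ-lactone, silane/Lewis acid deoxygenation of cyclic hemiketals, the acid-induced rearrangement of 2,5-diaryl-3,4-dimethyltetrahydrofuran lignans to aryltetralins (intramolecular Friedel–Crafts alkylation) and ionic hydrogenation of benzylic alcohols. The only ring closed is the six-membered carbocycle C1–C2–C7'–C8'–C8–C7, by 6-exo attack of the arene on the quinoid C7'=C1' bond of the cation. C7' is the only new stereocentre and is set by C8': allylic 1,3-strain holds the C8'–H bond in the plane of the cation, the tether brings ring A to the face opposite the C8' methyl group, and the 7',8'-trans (7'R) product should result whichever C7' epimer of 8 is used. The step needs ionisation at C7' rather than C7 and ring closure faster than hydride capture or proton loss: the pendant ring stabilises a cation better than ring A, whose 4-benzyloxy group is twisted out of conjugation by its two methoxy neighbours, C2 and C6 are equivalent and doubly activated so closure is fast with a single regiochemical outcome, and the large excess of silane should intercept the C7 cation before it loses the C8 proton.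

Step 6
Reactants: 15 (7'R,8R,8'R)-4,4'-bis(benzyloxy)-3,3',5-trimethoxy-2,7'-cyclolignan
Product: 16 (−)-(7'R,8R,8'R)-4,4'-dihydroxy-3,3',5-trimethoxy-2,7'-cyclolignan
Conditions: H2 (1 atm), Pd/C, EtOAc–EtOH, rt
Reagents that add atoms: none
Why: Catalytic hydrogenolysis cleaves both aryl benzyl ethers under neutral conditions and leaves the three all-carbon stereocentres untouched.

Compound list
1 | meso-2,3-dimethylsuccinic acid, (2R,3S)-2,3-dimethylbutanedioic acid | OC(=O)[C@@H](C)[C@H](C(=O)O)C | starting material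
2 | meso-2,3-dimethylsuccinic anhydride, (3R,4S)-3,4-dimethyloxolane-2,5-dione (cis) | O=C1OC(=O)[C@H](C)[C@@H]1C | intermediate
3 | 1-(benzyloxy)-4-bromo-2-methoxybenzene | Brc1ccc(OCc2ccccc2)c(OC)c1 | starting material
4 | [4-(benzyloxy)-3-methoxyphenyl]lithium | [Li]c1ccc(OCc2ccccc2)c(OC)c1 | intermediate
5 | [4-(benzyloxy)-3-methoxyphenyl]zinc trifluoromethanesulfonate | FC(F)(F)S(=O)(=O)O[Zn]c1ccc(OCc2ccccc2)c(OC)c1 | intermediate
6 | (2S,3R)-4-[4-(benzyloxy)-3-methoxyphenyl]-2,3-dimethyl-4-oxobutanoic acid | OC(=O)[C@@H](C)[C@H](C(=O)c1ccc(OCc2ccccc2)c(OC)c1)C | intermediate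
7 | (2S,3R,4RS)-4-[4-(benzyloxy)-3-methoxyphenyl]-4-hydroxy-2,3-dimethylbutanoic acid | OC(=O)[C@@H](C)[C@H](C(O)c1ccc(OCc2ccccc2)c(OC)c1)C | intermediate
8 | (3S,4R,5RS)-5-[4-(benzyloxy)-3-methoxyphenyl]-3,4-dimethyloxolan-2-one (3,4-cis) | O=C1OC(c2ccc(OCc3ccccc3)c(OC)c2)[C@H](C)[C@@H]1C | intermediate
9 | 4-bromo-2,6-dimethoxyphenol | Oc1c(OC)cc(Br)cc1OC | starting material
10 | 2-(benzyloxy)-5-bromo-1,3-dimethoxybenzene | COc1cc(Br)cc(OC)c1OCc1ccccc1 | intermediate
11 | [4-(benzyloxy)-3,5-dimethoxyphenyl]lithium | COc1cc([Li])cc(OC)c1OCc1ccccc1 | intermediate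
12 | (2RS,3S,4R,5RS)-2-[4-(benzyloxy)-3,5-dimethoxyphenyl]-5-[4-(benzyloxy)-3-methoxyphenyl]-3,4-dimethyloxolan-2-ol | OC1(c2cc(OC)c(OCc3ccccc3)c(OC)c2)OC(c2ccc(OCc3ccccc3)c(OC)c2)[C@H](C)[C@@H]1C | intermediate
13 | (2RS,3S,4R,5RS)-2-[4-(benzyloxy)-3,5-dimethoxyphenyl]-5-[4-(benzyloxy)-3-methoxyphenyl]-3,4-dimethyloxolane | COc1cc(C2OC(c3ccc(OCc4ccccc4)c(OC)c3)[C@H](C)[C@@H]2C)cc(OC)c1OCc1ccccc1 | intermediate
14 | 4,4'-bis(benzyloxy)-3,3',5-trimethoxy-2,7'-cyclolignan-7-ol, C7', C8 and C8' arranged as in 15, C7 epimers | COc1cc([C@@H]2c3c(cc(OC)c(OCc4ccccc4)c3OC)C(O)[C@@H](C)[C@H]2C)ccc1OCc1ccccc1 | intermediate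
15 | (7'R,8R,8'R)-4,4'-bis(benzyloxy)-3,3',5-trimethoxy-2,7'-cyclolignan (7',8'-trans, 8,8'-cis) | COc1cc([C@@H]2c3c(cc(OC)c(OCc4ccccc4)c3OC)C[C@@H](C)[C@H]2C)ccc1OCc1ccccc1 | intermediate
16 | (−)-(7'R,8R,8'R)-4,4'-dihydroxy-3,3',5-trimethoxy-2,7'-cyclolignan | COc1cc([C@@H]2c3c(cc(OC)c(O)c3OC)C[C@@H](C)[C@H]2C)ccc1O | target

Total step count: 6. Longest linear sequence: 5 steps (1 → 2 → 6 → 8 → 15 → 16).

Steps most likely to fail

**Step 5.** Three processes may go wrong.
- A second aryllithium may add to the opened keto alkoxide.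
- Hydride may capture the C7' cation before the ring closes.
- The C7 cation may lose a proton, which would erase C8.

The fallback sets out from 6 (with 10) and comes back at 15. It brings C7 to the CH2 level before any cation is made.
- BH3·SMe2 (THF, −10 °C) reduces the carboxyl group of 6 chemoselectively to the hydroxy ketone (2R,3S)-1-[4-(benzyloxy)-3-methoxyphenyl]-4-hydroxy-2,3-dimethylbutan-1-one F1.
- An Appel-type iodination (I2, PPh3, imidazole) gives the iodo ketone (2R,3S)-1-[4-(benzyloxy)-3-methoxyphenyl]-4-iodo-2,3-dimethylbutan-1-one F2.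
- A nickel-catalysed reductive cross-electrophile coupling with 10 (NiCl2(dme), 4,4'-di-tert-butyl-2,2'-bipyridine, Zn, DMA) forms C1–C7. It gives the diaryl ketone (2R,3R)-4-[4-(benzyloxy)-3,5-dimethoxyphenyl]-1-[4-(benzyloxy)-3-methoxyphenyl]-2,3-dimethylbutan-1-one F3.
- NaBH4 gives the benzylic alcohol (1RS,2R,3R)-4-[4-(benzyloxy)-3,5-dimethoxyphenyl]-1-[4-(benzyloxy)-3-methoxyphenyl]-2,3-dimethylbutan-1-ol F4.
- TFA in CH2Cl2 at 0 °C closes C2–C7' by the same Friedel–Crafts alkylation to 15.

No cation can arise at C7, at the price of forming the two aryl–carbon bonds in separate flasks.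

**Step 2.** Three processes may go wrong.
- The catalyst may discriminate imperfectly between the two enantiotopic carbonyl groups.
- Transmetalation from zinc to rhodium may be sluggish.
- The new ketone may enolise at 50 °C.

The fallback sets out from 2 (with 3 through arylzinc 5) and comes back at 8. It separates the asymmetric event from the C–C bond formation.
- Alkaloid-catalysed methanolysis of 2 ((DHQ)2AQN or (DHQD)2AQN, with the pseudo-enantiomer chosen for the 2R,3S product, MeOH, Et2O, low temperature) gives the hemiester (2R,3S)-4-methoxy-2,3-dimethyl-4-oxobutanoic acid F5.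
- Oxalyl chloride with catalytic DMF gives the acid chloride methyl (2S,3R)-4-chloro-2,3-dimethyl-4-oxobutanoate F6.
- A Negishi acylation with 5 under Pd(PPh3)4 gives the keto ester methyl (2S,3R)-4-[4-(benzyloxy)-3-methoxyphenyl]-2,3-dimethyl-4-oxobutanoate F7.
- NaBH4 gives the hydroxy ester methyl (2S,3R,4RS)-4-[4-(benzyloxy)-3-methoxyphenyl]-4-hydroxy-2,3-dimethylbutanoate F8, which lactonises with loss of methanol to 8.

**Step 3.** The aryl ketone may enolise in the basic protic medium and epimerise C8' before hydride delivery. The electron-rich benzylic alcohol may also ionise during the acidic lactonisation.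

The fallback sets out from 6 and comes back at 8. It over-reduces in an aprotic medium and then re-oxidises.
- LiAlH4 (THF, −78 °C → rt) reduces the ketone first and then the carboxylate to the diol (1RS,2R,3S)-1-[4-(benzyloxy)-3-methoxyphenyl]-2,3-dimethylbutane-1,4-diol F9.
- TEMPO with PhI(OAc)2 in CH2Cl2 oxidises the primary alcohol.
- The lactol (3S,4R)-5-[4-(benzyloxy)-3-methoxyphenyl]-3,4-dimethyloxolan-2-ol F10 that forms is oxidised on to 8 under neutral conditions.

Further compounds
F1 | step 5 | (2R,3S)-1-[4-(benzyloxy)-3-methoxyphenyl]-4-hydroxy-2,3-dimethylbutan-1-one | OC[C@@H](C)[C@H](C(=O)c1ccc(OCc2ccccc2)c(OC)c1)C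
F2 | step 5 | (2R,3S)-1-[4-(benzyloxy)-3-methoxyphenyl]-4-iodo-2,3-dimethylbutan-1-one | IC[C@@H](C)[C@H](C(=O)c1ccc(OCc2ccccc2)c(OC)c1)C
F3 | step 5 | (2R,3R)-4-[4-(benzyloxy)-3,5-dimethoxyphenyl]-1-[4-(benzyloxy)-3-methoxyphenyl]-2,3-dimethylbutan-1-one | COc1cc(C[C@@H](C)[C@H](C(=O)c2ccc(OCc3ccccc3)c(OC)c2)C)cc(OC)c1OCc1ccccc1
F4 | step 5 | (1RS,2R,3R)-4-[4-(benzyloxy)-3,5-dimethoxyphenyl]-1-[4-(benzyloxy)-3-methoxyphenyl]-2,3-dimethylbutan-1-ol | COc1cc(C[C@@H](C)[C@H](C(O)c2ccc(OCc3ccccc3)c(OC)c2)C)cc(OC)c1OCc1ccccc1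
F5 | step 2 | (2R,3S)-4-methoxy-2,3-dimethyl-4-oxobutanoic acid | COC(=O)[C@@H](C)[C@H](C(=O)O)C
F6 | step 2 | methyl (2S,3R)-4-chloro-2,3-dimethyl-4-oxobutanoate | COC(=O)[C@@H](C)[C@H](C(=O)Cl)C
F7 | step 2 | methyl (2S,3R)-4-[4-(benzyloxy)-3-methoxyphenyl]-2,3-dimethyl-4-oxobutanoate | COC(=O)[C@@H](C)[C@H](C(=O)c1ccc(OCc2ccccc2)c(OC)c1)C
F8 | step 2 | methyl (2S,3R,4RS)-4-[4-(benzyloxy)-3-methoxyphenyl]-4-hydroxy-2,3-dimethylbutanoate | COC(=O)[C@@H](C)[C@H](C(O)c1ccc(OCc2ccccc2)c(OC)c1)C
F9 | step 3 | (1RS,2R,3S)-1-[4-(benzyloxy)-3-methoxyphenyl]-2,3-dimethylbutane-1,4-diol | OC[C@@H](C)[C@H](C(O)c1ccc(OCc2ccccc2)c(OC)c1)C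
F10 | step 3 | (3S,4R)-5-[4-(benzyloxy)-3-methoxyphenyl]-3,4-dimethyloxolan-2-ol (C2 and C5 epimers) | OC1OC(c2ccc(OCc3ccccc3)c(OC)c2)[C@H](C)[C@@H]1C
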